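# Synthesis plan for 6-hydroxy-8-(2-hydroxy-4-methoxy-6-pentylphenoxy)-3-pentyl-1H-isochromen-1-one (22)

Numbering used throughout: isocoumarin atoms C1 (lactone carbonyl), O2, C3 (pentyl), C4, C4a, C5–C8, C8a. Ring A is the benzo ring. Ring B is the phenoxy ring C1'–C6' (C1' ether carbon, C2' OH, C4' OMe, C6' pentyl).

## The problem

The target joins a 3-pentylisocoumarin to a second arene through a diaryl ether. The ether oxygen is flanked by the C8a carbonyl on ring A and by hydroxyl and pentyl on ring B, so arylation of either phenol by copper or SNAr chemistry is the hardest bond to make. There is no stereocentre; sp3 centres made on the way may be left as mixtures as long as all are erased. Three phenolic oxygens must be told apart: O6 and O2' end free, O4' carries methyl. The methyl must therefore go onto one of two similar ring B oxygens, and the protecting groups elsewhere must come off without touching it. The enol lactone (C1–O2–C3=C4) opens with hydroxide or alkoxide and its double bond can be hydrogenated, so it is best closed late and under acid. The enabling feature is that the oxygens at C2' and C4' are 1,3-related: ring B is a masked cyclohexane-1,3-dione. In that dione C1' is an sp3 carbon next to the C2' carbonyl, i.e. the α-carbon of an ester in an open-chain precursor, so the crowded O–C1' bond can be made on an acetate unit rather than by arylation. Two hazards come with this. A dihydro ring carrying the aryloxy group at C1' can aromatise by losing the ring A phenol instead of two hydrogens if an electron-rich diene ever spans C2'–C5'. And the ring A ester sits five atoms from C1' and invites Dieckmann closure to a benzofuranone whenever C1' is a carbanion.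

## Retrosynthesis

**22 to 21.** The two free phenols are uncovered last by cutting two O–benzyl bonds. Methyl ethers could not be distinguished from the C4' methoxy group, and silyl ethers would not survive the alkoxide and amide bases upstream. The forward step must cleave benzyl but spare the aryl methyl ether, the diaryl ether and the C3=C4 bond, which argues for BCl3 with a cation scavenger rather than hydrogenolysis.

**21 to 20.** The lactone acyl–oxygen bond O2–C1 is cut, giving keto ester 20. Closure must be acid-catalysed: under base the ketone's other α-carbon would close a C–C bond on the ester to give a naphthalene-1,3-diol.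

**20 to 16 and 19.** The C3–C4 bond is cut between the benzylic carbon of toluate 16 and Weinreb amide 19 (made from hexanoyl chloride 17 and amine salt 18). An alkyne-based closure would need a halide or triflate at C4a, whereas the methyl group is already present in methyl orsellinate. The forward step is a lateral lithiation that must leave two benzyl ethers and ring B alone.

**16 to 15, 13 and 12.** Removing the C2' benzyl group gives phenol 15. Adding two hydrogens across C1'–C6' gives vinylogous ester 13. Cutting the O–CH3 bond gives dione 12. The choice between the two ring B oxygens is thus made at the dione stage, where the C2' carbonyl is screened by the substituted C1' and the C4' carbonyl is not. A resorcinol would offer a weaker bias. The benzyl group on O2' keeps that oxygen from consuming base or closing a seven-membered aryl ester on the ring A carboxyl in the later steps.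

**12 to 10.** A carboxyl group is put back on C5' as a tert-butyl ester. A methyl ester there could not be removed without risk to the hindered ring A methyl ester; the tert-butyl ester falls to acid alone.

**10 to 7 and 8.** This is the central cut: C5'–C6' and C2'–C3' are broken, taking ring B apart into enoate 7 and tert-butyl acetoacetate 8. The neighbouring cut (C5'–C6' and C3'–C4', an enone plus a malonate) is also sound and is held in reserve. Keeping ring B aromatic and coupling it as a phenol would bring back the hindered arylation. After this cut ring B is gone and the diaryl ether has become an α-aryloxy ester.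

**7 to 5 and 6.** The C1'=C6' double bond is cut by Horner–Wadsworth–Emmons logic into phosphonate 5 and hexanal 6. An aldol condensation of a plain aryloxyacetate would form a free ester enolate beside the ring A benzoate, which is the textbook route to 3-hydroxybenzofuran-2-carboxylates. The stabilised phosphonate anion avoids this.

**5 to 4 and 2; 4 to 3; 2 to 1.** The O–C1' bond is cut to phenol 4 and diazophosphonoacetate 2 (carbenoid O–H insertion). Phenol 4 is the 4-O-benzyl ether of methyl orsellinate 3, whose chelated 2-OH is left free by a selective alkylation. Diazo compound 2 comes from trimethyl phosphonoacetate 1 by diazo transfer.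

## Roads not taken

**Alternative 1: hexadehydro-Diels–Alder cascade.**
- Cut: ring A itself (C4a–C8a and C7–C8) together with the C6–O bond.
- Forward: heating the ester-tethered triyne A2 would join its 1,3-diyne (C4a, C5, C6, C7) to its aryloxy-ynoate (C8, C8a). The C5–C6 aryne would then take up acetic acid to give the dihydroisocoumarin acetate A1.
- Merits: ring A and the lactone ring form in one metal-free step, and the ether oxygen is in place before the ring exists.
- Weak points:
  - The ynoate of A2 is an ynol ether of the hindered phenol A3. A3 needs several steps, and the ynol ether is a sensitive, strongly electrophilic function.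
  - The four-atom tether closes a six-membered ring more slowly than the usual three-atom tethers, at temperatures where a terminal diyne polymerises.
  - Nothing nearby dictates whether acetate ends at C6 or C5.
  - A1 is at the dihydro level with a superfluous C3 stereocentre, so dehydrogenation, acetate cleavage and debenzylation follow.
- Comparison: it is better in that O6 needs no protecting group until the aryne is trapped. Against this, the chosen plan builds ring B from hexanal and acetoacetate and never needs A3 or an ynol ether.

**Alternative 2: aryne, phenoxide and carbon dioxide.**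
- Cut: C8–O and C8a–C1.
- Forward: fluoride releases the aryne from silyl triflate A5. The caesium salt of phenol A3 adds at C8, away from the flanking benzyloxy group, and the C8a anion is carboxylated to give acid A4.
- Merits: addition to an aryne tolerates ortho substitution of the nucleophile far better than copper coupling. The hardest bond and the carboxyl carbon are installed together with inductive regiocontrol.
- Weak points:
  - A4 carries oxygen, not carbon, at C4a. The pyranone carbons must follow by selective cleavage of one of three benzyl ethers, triflation, alkynylation and cyclisation.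
  - The aryl anion may be protonated instead of carboxylated.
  - Both A3 and A5 need multistep preparation.
- Comparison: it is more convergent and forms the diaryl ether more directly, a real advantage. The chosen plan sets against it that all carbon substituents of ring A are already in methyl orsellinate and that no hindered phenol must be prepared.

**Alternative 3: carboxylate-directed C–H annulation.**
- Cut: C4a–C4 and O2–C3.
- Forward: acid A7 and sulfoxonium ylide A8 under [Cp*RhCl2]2 (trivalent rhodium) undergo C–H rhodation at the only free ortho position, insertion of the ylide carbon and cyclocondensation to give isocoumarin A6.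
- Merits: the pyranone closes at the right oxidation level in one step, without strong base and without regiochemical doubt. A6 is the same compound as 21, which the chosen plan reaches from 16 in two steps.
- Weak points: all depends on A7, the tri-ortho-substituted diaryl ether. It would have to come from coupling A3 with an ortho-halobenzoate, so the hindered arylation and the synthesis of A3 are moved to the front, not solved.
- Comparison: taken alone this endgame is shorter and gentler than lateral lithiation plus lactonisation. The chosen plan wins on the ether bond, made as an insertion at an sp3 carbon, and on ring B, grown around that bond. If A7 were at hand, this would be the better finish.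

Key step: step 5

## Remarks on the chemistry

- The target has no stereocentre.
- Enoate 7 is drawn as the expected major 2Z isomer. The 2E isomer gives the same annulation product 10, so the mixture can be carried on.

## Route

Step 1
Reactants: 1 trimethyl phosphonoacetate
Product: 2 methyl 2-diazo-2-(dimethoxyphosphoryl)acetate
Conditions: NaH, THF, 0 °C; 4-AcNHC6H4SO2N3, 0 °C → rt; H2O work-up
Reagents that add atoms: 4-acetamidobenzenesulfonyl azide, CC(=O)Nc1ccc(cc1)S(=O)(=O)N=[N+]=[N-]
Why: Regitz diazo transfer; the sodium salt of the phosphonoacetate attacks the terminal azide nitrogen and the triazene collapses to the diazo compound and the sulfonamide anion, the standard preparation of diazophosphonoacetates.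

Step 2
Reactants: 3 methyl orsellinate
Product: 4 methyl 4-(benzyloxy)-2-hydroxy-6-methylbenzoate
Conditions: BnBr (1 equiv), K2CO3, acetone, reflux
Reagents that add atoms: benzyl bromide, BrCc1ccccc1
Why: Williamson ether synthesis; the 2-OH is chelated to the ester carbonyl and flanked by it, so one equivalent of benzyl bromide takes the para 4-OH.

Step 3
Reactants: 4 methyl 4-(benzyloxy)-2-hydroxy-6-methylbenzoate; 2 methyl 2-diazo-2-(dimethoxyphosphoryl)acetate
Product: 5 methyl 4-(benzyloxy)-2-[1-(dimethoxyphosphoryl)-2-methoxy-2-oxoethoxy]-6-methylbenzoate (racemic)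
Conditions: Rh2(OAc)4 (cat.), PhMe, 80 °C, slow addition of 2
Reagents that add atoms: none
Why: Rhodium carbenoid O–H insertion (divalent rhodium carboxylate catalysis), the known route from phenols to 2-aryloxyphosphonoacetates; the phenol oxygen attacks the acceptor-substituted carbenoid and a proton shift completes the crowded O–C1' bond without any arylation. The new stereocentre is racemic and disappears in step 4.

Step 4
Reactants: 5 methyl 4-(benzyloxy)-2-[1-(dimethoxyphosphoryl)-2-methoxy-2-oxoethoxy]-6-methylbenzoate; 6 hexanal
Product: 7 methyl (2Z)-2-[5-(benzyloxy)-2-(methoxycarbonyl)-3-methylphenoxy]oct-2-enoate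
Conditions: LiCl, DBU, MeCN, 0 °C → rt
Reagents that add atoms: none
Why: Horner–Wadsworth–Emmons olefination under LiCl/amine conditions; the stabilised anion is formed in the presence of the aldehyde and consumed at once, so it has no time to attack the neighbouring benzoate. α-Oxygenated phosphonoacetates give mainly the Z enoate (alkyl trans to the ester).

Step 5
Reactants: 7 methyl (2Z)-2-[5-(benzyloxy)-2-(methoxycarbonyl)-3-methylphenoxy]oct-2-enoate; 8 tert-butyl acetoacetate
Product: 10 methyl 4-(benzyloxy)-2-{[5-(tert-butoxycarbonyl)-2,4-dioxo-6-pentylcyclohexyl]oxy}-6-methylbenzoate (mixture of stereoisomers and enol forms), via Michael adduct 9 (not isolated)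
Conditions: KOt-Bu (1.2 equiv), t-BuOH–THF, rt → 70 °C; then aq. HCl
Reagents that add atoms: none
Why: Tandem Michael addition–Claisen condensation, the classical annulation of acetoacetates with crotonate-type enoates to 5-alkylcyclohexane-1,3-dione-4-carboxylates. The potassium enolate of 8 adds through its central carbon (C5') to the β-carbon C6' of 7, and the α-aryloxy ester carbanion formed at C1' is protonated by tert-butanol to give 9. Equilibrium deprotonation of the acetyl methyl group (C3') of 9 then lets it attack the methyl ester carbonyl (C2') in a 6-exo-trig closure that expels methoxide and forms the only ring made here. The product is deprotonated at once between its two ketones, and this stabilised enolate is the thermodynamic sink that pulls the reversible Michael step forward. C1', C5' and C6' become stereocentres under no control beyond equilibration, and none is needed because all three are flattened in steps 6 to 8. The step needs conjugate rather than carbonyl addition, which the soft stabilised donor secures, and Claisen closure on the C2' ester rather than Dieckmann closure of the C1' carbanion on the ring A benzoate. That side product would be a benzofuranone β-keto ester with a quaternary carbon; it cannot be deprotonated and is reopened by the methoxide set free, whereas 10 leaves the equilibrium as its enolate. The tert-butyl ester is too hindered to serve as Claisen acceptor or to exchange, so it arrives intact for step 6.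

Step 6
Reactants: 10 methyl 4-(benzyloxy)-2-{[5-(tert-butoxycarbonyl)-2,4-dioxo-6-pentylcyclohexyl]oxy}-6-methylbenzoate
Product: 12 methyl 4-(benzyloxy)-2-[(2,4-dioxo-6-pentylcyclohexyl)oxy]-6-methylbenzoate (mixture of stereoisomers and enol forms), via keto acid 11 (not isolated)
Conditions: CF3CO2H, CH2Cl2, 0 °C → rt; then PhMe, 50 °C
Reagents that add atoms: none
Why: Acidolysis of the tert-butyl ester (loss of isobutene) gives β-keto acid 11, which decarboxylates through the usual six-membered transition state on gentle warming. The methyl benzoate and benzyl ether are inert to the acid at room temperature, and the temperature is kept low so the dione is not driven towards loss of the ring A phenol.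

Step 7
Reactants: 12 methyl 4-(benzyloxy)-2-[(2,4-dioxo-6-pentylcyclohexyl)oxy]-6-methylbenzoate
Product: 13 methyl 4-(benzyloxy)-2-[(4-methoxy-2-oxo-6-pentylcyclohex-3-en-1-yl)oxy]-6-methylbenzoate (mixture of diastereomers)
Conditions: HC(OMe)3, TsOH·H2O (cat.), MeOH, rt
Reagents that add atoms: trimethyl orthoformate, COC(OC)OC
Why: Acid-catalysed enol ether formation of a cyclic 1,3-dione with the orthoformate as water scavenger; methanol should enter at C4', flanked only by a methylene, rather than at C2', which is screened by the aryloxy-bearing C1'. This follows the known preference of 4-substituted cyclohexane-1,3-diones to etherify at the remote carbonyl, and the reaction is reversible, so a minor isomer can be re-equilibrated.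

Step 8
Reactants: 13 methyl 4-(benzyloxy)-2-[(4-methoxy-2-oxo-6-pentylcyclohex-3-en-1-yl)oxy]-6-methylbenzoate
Product: 15 methyl 4-(benzyloxy)-2-(2-hydroxy-4-methoxy-6-pentylphenoxy)-6-methylbenzoate, via selenide 14 (not isolated)
Conditions: LiN(i-Pr)2 (1.1 equiv), THF, −78 °C; PhSeBr, −78 °C; then H2O2, pyridine, CH2Cl2, 0 °C → rt
Reagents that add atoms: none
Why: Enolate selenenylation and selenoxide syn elimination; kinetic deprotonation of a 3-alkoxycyclohexenone occurs at the α' carbon (C1', further acidified by the aryloxy group), which puts that group on an sp2 carbon where it cannot be expelled. Selenium should enter anti to the pentyl group and thus cis to H-6' as the syn elimination requires, and the cross-conjugated dienone tautomerises to the phenol.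

Step 9
Reactants: 15 methyl 4-(benzyloxy)-2-(2-hydroxy-4-methoxy-6-pentylphenoxy)-6-methylbenzoate
Product: 16 methyl 4-(benzyloxy)-2-[2-(benzyloxy)-4-methoxy-6-pentylphenoxy]-6-methylbenzoate
Conditions: BnBr, K2CO3, DMF, 50 °C
Reagents that add atoms: benzyl bromide, BrCc1ccccc1
Why: Williamson ether synthesis; blocking O2' keeps it from consuming base in step 11 and from closing a seven-membered aryl ester on the ring A carboxyl in steps 11 and 12.

Step 10
Reactants: 17 hexanoyl chloride; 18 N,O-dimethylhydroxylamine hydrochloride
Product: 19 N-methoxy-N-methylhexanamide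
Conditions: Et3N, CH2Cl2, 0 °C → rt
Reagents that add atoms: none
Why: Acylation of an amine with an acid chloride, the standard preparation of a Weinreb amide.

Step 11
Reactants: 16 methyl 4-(benzyloxy)-2-[2-(benzyloxy)-4-methoxy-6-pentylphenoxy]-6-methylbenzoate; 19 N-methoxy-N-methylhexanamide
Product: 20 methyl 4-(benzyloxy)-2-[2-(benzyloxy)-4-methoxy-6-pentylphenoxy]-6-(2-oxoheptyl)benzoate
Conditions: LiN(i-Pr)2 (2 equiv), THF, −78 °C; then 19, −78 → −40 °C; aq. HCl
Reagents that add atoms: none
Why: Lateral lithiation of an ortho-toluate and acylation; the ester-stabilised benzylic anion adds to the Weinreb amide to give a chelated tetrahedral intermediate that survives until the quench, so the ketone is not attacked again. Benzyl ethers are known to tolerate this amide base at −78 °C.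

Step 12
Reactants: 20 methyl 4-(benzyloxy)-2-[2-(benzyloxy)-4-methoxy-6-pentylphenoxy]-6-(2-oxoheptyl)benzoate
Product: 21 6-(benzyloxy)-8-[2-(benzyloxy)-4-methoxy-6-pentylphenoxy]-3-pentyl-1H-isochromen-1-one
Conditions: TsOH·H2O (cat.), PhMe, reflux, removal of MeOH
Reagents that add atoms: none
Why: Acid-catalysed enol lactonisation; the enol oxygen attacks the protonated ester in a 6-exo-trig closure and methanol is distilled out. Acid is used because an enolate would instead close a C–C bond on the ester to give a naphthalenediol.

Step 13
Reactants: 21 6-(benzyloxy)-8-[2-(benzyloxy)-4-methoxy-6-pentylphenoxy]-3-pentyl-1H-isochromen-1-one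
Product: 22 6-hydroxy-8-(2-hydroxy-4-methoxy-6-pentylphenoxy)-3-pentyl-1H-isochromen-1-one
Conditions: BCl3, C6HMe5, CH2Cl2, −78 °C; then H2O
Reagents that add atoms: none
Why: Lewis acid debenzylation with pentamethylbenzene as a non-basic benzyl cation scavenger; at −78 °C aryl benzyl ethers are cleaved while the aryl methyl ether (no chelating carbonyl beside it), the diaryl ether and the enol lactone are left. Hydrogenolysis is avoided because it could saturate C3=C4.

## Compound list

1 | trimethyl phosphonoacetate | COC(=O)CP(=O)(OC)OC | starting material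
2 | methyl 2-diazo-2-(dimethoxyphosphoryl)acetate | COC(=O)C(=[N+]=[N-])P(=O)(OC)OC | intermediate
3 | methyl orsellinate (methyl 2,4-dihydroxy-6-methylbenzoate) | COC(=O)c1c(C)cc(O)cc1O | starting material
4 | methyl 4-(benzyloxy)-2-hydroxy-6-methylbenzoate | COC(=O)c1c(C)cc(OCc2ccccc2)cc1O | intermediate
5 | methyl 4-(benzyloxy)-2-[1-(dimethoxyphosphoryl)-2-methoxy-2-oxoethoxy]-6-methylbenzoate (racemic) | COC(=O)C(Oc1cc(OCc2ccccc2)cc(C)c1C(=O)OC)P(=O)(OC)OC | intermediate
6 | hexanal | CCCCCC=O | starting material
7 | methyl (2Z)-2-[5-(benzyloxy)-2-(methoxycarbonyl)-3-methylphenoxy]oct-2-enoate | CCCCC/C=C(\Oc1cc(OCc2ccccc2)cc(C)c1C(=O)OC)C(=O)OC | intermediate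
8 | tert-butyl acetoacetate | CC(=O)CC(=O)OC(C)(C)C | starting material
9 | 1-tert-butyl 5-methyl 2-acetyl-4-[5-(benzyloxy)-2-(methoxycarbonyl)-3-methylphenoxy]-3-pentylpentanedioate (mixture of stereoisomers; not isolated) | CCCCCC(C(C(C)=O)C(=O)OC(C)(C)C)C(Oc1cc(OCc2ccccc2)cc(C)c1C(=O)OC)C(=O)OC | intermediate
10 | methyl 4-(benzyloxy)-2-{[5-(tert-butoxycarbonyl)-2,4-dioxo-6-pentylcyclohexyl]oxy}-6-methylbenzoate (mixture of stereoisomers and enol forms) | CCCCCC1C(C(=O)OC(C)(C)C)C(=O)CC(=O)C1Oc1cc(OCc2ccccc2)cc(C)c1C(=O)OC | intermediate
11 | 3-[5-(benzyloxy)-2-(methoxycarbonyl)-3-methylphenoxy]-4,6-dioxo-2-pentylcyclohexane-1-carboxylic acid (mixture of stereoisomers; not isolated) | CCCCCC1C(C(=O)O)C(=O)CC(=O)C1Oc1cc(OCc2ccccc2)cc(C)c1C(=O)OC | intermediate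
12 | methyl 4-(benzyloxy)-2-[(2,4-dioxo-6-pentylcyclohexyl)oxy]-6-methylbenzoate (mixture of stereoisomers and enol forms) | CCCCCC1CC(=O)CC(=O)C1Oc1cc(OCc2ccccc2)cc(C)c1C(=O)OC | intermediate
13 | methyl 4-(benzyloxy)-2-[(4-methoxy-2-oxo-6-pentylcyclohex-3-en-1-yl)oxy]-6-methylbenzoate (mixture of diastereomers) | CCCCCC1CC(OC)=CC(=O)C1Oc1cc(OCc2ccccc2)cc(C)c1C(=O)OC | intermediate
14 | methyl 4-(benzyloxy)-2-{[4-methoxy-2-oxo-6-pentyl-1-(phenylselanyl)cyclohex-3-en-1-yl]oxy}-6-methylbenzoate (racemic, phenylselanyl trans to pentyl, one enantiomer drawn; not isolated) | CCCCC[C@H]1CC(OC)=CC(=O)[C@@]1([Se]c1ccccc1)Oc1cc(OCc2ccccc2)cc(C)c1C(=O)OC | intermediate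
15 | methyl 4-(benzyloxy)-2-(2-hydroxy-4-methoxy-6-pentylphenoxy)-6-methylbenzoate | CCCCCc1cc(OC)cc(O)c1Oc1cc(OCc2ccccc2)cc(C)c1C(=O)OC | intermediate
16 | methyl 4-(benzyloxy)-2-[2-(benzyloxy)-4-methoxy-6-pentylphenoxy]-6-methylbenzoate | CCCCCc1cc(OC)cc(OCc2ccccc2)c1Oc1cc(OCc2ccccc2)cc(C)c1C(=O)OC | intermediate
17 | hexanoyl chloride | CCCCCC(=O)Cl | starting material
18 | N,O-dimethylhydroxylamine hydrochloride | CNOC.Cl | starting material
19 | N-methoxy-N-methylhexanamide | CCCCCC(=O)N(C)OC | intermediate
20 | methyl 4-(benzyloxy)-2-[2-(benzyloxy)-4-methoxy-6-pentylphenoxy]-6-(2-oxoheptyl)benzoate | CCCCCC(=O)Cc1cc(OCc2ccccc2)cc(Oc2c(CCCCC)cc(OC)cc2OCc2ccccc2)c1C(=O)OC | intermediate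
21 | 6-(benzyloxy)-8-[2-(benzyloxy)-4-methoxy-6-pentylphenoxy]-3-pentyl-1H-isochromen-1-one | CCCCCc1cc2cc(OCc3ccccc3)cc(Oc3c(CCCCC)cc(OC)cc3OCc3ccccc3)c2c(=O)o1 | intermediate
22 | 6-hydroxy-8-(2-hydroxy-4-methoxy-6-pentylphenoxy)-3-pentyl-1H-isochromen-1-one | CCCCCc1cc2cc(O)cc(Oc3c(O)cc(OC)cc3CCCCC)c2c(=O)o1 | target

## Step count and risk

Total: 13 steps. Longest linear sequence: 11 steps from methyl orsellinate 3 (steps 2–9 and 11–13); steps 1 and 10 are one-step side branches.

**Step 5 (key step).** The most likely failure is a sluggish, reversible conjugate addition, since the acceptor is β-alkylated and carries an α-oxygen donor. Deconjugation of the enoate, or Dieckmann closure of the transient C1' carbanion on the ring A ester, would then take over. Fallback: the same ring is closed with the roles exchanged, using a more electrophilic enone and a malonate.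
- Phenol 4 undergoes Rh2(OAc)4-catalysed O–H insertion with commercial dimethyl (1-diazo-2-oxopropyl)phosphonate to give methyl 4-(benzyloxy)-2-{[1-(dimethoxyphosphoryl)-2-oxopropyl]oxy}-6-methylbenzoate F1.
- Olefination of F1 with hexanal 6 (LiCl, DBU) gives the enone methyl 4-(benzyloxy)-6-methyl-2-{[(3Z)-2-oxonon-3-en-3-yl]oxy}benzoate F2.
- F2 with tert-butyl methyl malonate and NaOMe passes through the Michael adduct 1-tert-butyl 3-methyl 2-{2-[5-(benzyloxy)-2-(methoxycarbonyl)-3-methylphenoxy]-3-oxo-1-pentylbutyl}propanedioate F3.
- The ketone methyl group of F3 closes on the methyl ester, and the route is rejoined at 10.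

**Step 3.** The chelated, doubly flanked phenol may insert slowly, so that carbenoid dimerisation or attack on the ester carbonyl or the arene competes. Fallback: the O–C1' bond is made by plain alkylation.
- Phenol 4 with methyl bromoacetate (K2CO3, DMF) gives methyl 4-(benzyloxy)-2-(2-methoxy-2-oxoethoxy)-6-methylbenzoate F4.
- Its lithium enolate (lithium diisopropylamide, −78 °C, kept cold to hold back Dieckmann closure) adds to hexanal 6 to give the aldol methyl 4-(benzyloxy)-2-[(3-hydroxy-1-methoxy-1-oxooctan-2-yl)oxy]-6-methylbenzoate F5.
- Mesylation gives methyl 4-(benzyloxy)-2-({1-methoxy-3-[(methanesulfonyl)oxy]-1-oxooctan-2-yl}oxy)-6-methylbenzoate F6, and elimination with DBU returns to 7.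

**Step 7.** The risk is poor site selectivity between the two carbonyl groups, giving both enol ethers. Fallback: the ring B ester is kept and used to direct both alkylations, as the ring A ester does in step 2.
- Compound 10 is dehydrogenated (DDQ, dioxane) to tert-butyl 3-[5-(benzyloxy)-2-(methoxycarbonyl)-3-methylphenoxy]-4,6-dihydroxy-2-pentylbenzoate F7.
- Benzylation goes to the unchelated hydroxyl para to the ester (C2'), giving tert-butyl 4-(benzyloxy)-3-[5-(benzyloxy)-2-(methoxycarbonyl)-3-methylphenoxy]-6-hydroxy-2-pentylbenzoate F8.
- Methylation of the chelated hydroxyl (MeI, K2CO3, DMF) gives tert-butyl 4-(benzyloxy)-3-[5-(benzyloxy)-2-(methoxycarbonyl)-3-methylphenoxy]-6-methoxy-2-pentylbenzoate F9.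
- CF3CO2H gives 4-(benzyloxy)-3-[5-(benzyloxy)-2-(methoxycarbonyl)-3-methylphenoxy]-6-methoxy-2-pentylbenzoic acid F10.
- Protodecarboxylation (Ag2CO3 cat., AcOH, DMSO, 120 °C) rejoins the route at 16.

**Step 8.** The C1' lithium enolate may close on the ring A ester before it meets the selenium electrophile. Enolisation towards C5' instead would open the way to loss of the ring A phenol. Fallback: the enolate is trapped as it forms. Lithium diisopropylamide is added to 13 in the presence of Me3SiCl at −78 °C to give the cross-conjugated silyl dienol ether methyl 4-(benzyloxy)-2-({4-methoxy-6-pentyl-2-[(trimethylsilyl)oxy]cyclohexa-1,3-dien-1-yl}oxy)-6-methylbenzoate F11. Saegusa oxidation with Pd(OAc)2 (divalent palladium) in MeCN then gives 15.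

**Step 12.** The hindered ester may lactonise incompletely, or benzyl groups may be lost or migrate under acid at reflux. Fallback: the lactone is closed from the acid.
- Ester 16 is hydrolysed (KOH, DMSO–H2O, 100 °C) to 4-(benzyloxy)-2-[2-(benzyloxy)-4-methoxy-6-pentylphenoxy]-6-methylbenzoic acid F12.
- Its dianion (2 equiv lithium diisopropylamide) is acylated with 19 to give 4-(benzyloxy)-2-[2-(benzyloxy)-4-methoxy-6-pentylphenoxy]-6-(2-oxoheptyl)benzoic acid F13.
- Acetic anhydride closes F13 to 21.

## Further compounds

F1 | step 5 | methyl 4-(benzyloxy)-2-{[1-(dimethoxyphosphoryl)-2-oxopropyl]oxy}-6-methylbenzoate (racemic) | CC(=O)C(Oc1cc(OCc2ccccc2)cc(C)c1C(=O)OC)P(=O)(OC)OC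
F2 | step 5 | methyl 4-(benzyloxy)-6-methyl-2-{[(3Z)-2-oxonon-3-en-3-yl]oxy}benzoate | CCCCC/C=C(\Oc1cc(OCc2ccccc2)cc(C)c1C(=O)OC)C(C)=O
F3 | step 5 | 1-tert-butyl 3-methyl 2-{2-[5-(benzyloxy)-2-(methoxycarbonyl)-3-methylphenoxy]-3-oxo-1-pentylbutyl}propanedioate (mixture of stereoisomers) | CCCCCC(C(C(=O)OC)C(=O)OC(C)(C)C)C(Oc1cc(OCc2ccccc2)cc(C)c1C(=O)OC)C(C)=O
F4 | step 3 | methyl 4-(benzyloxy)-2-(2-methoxy-2-oxoethoxy)-6-methylbenzoate | COC(=O)COc1cc(OCc2ccccc2)cc(C)c1C(=O)OC
F5 | step 3 | methyl 4-(benzyloxy)-2-[(3-hydroxy-1-methoxy-1-oxooctan-2-yl)oxy]-6-methylbenzoate (mixture of diastereomers) | CCCCCC(O)C(Oc1cc(OCc2ccccc2)cc(C)c1C(=O)OC)C(=O)OC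
F6 | step 3 | methyl 4-(benzyloxy)-2-({1-methoxy-3-[(methanesulfonyl)oxy]-1-oxooctan-2-yl}oxy)-6-methylbenzoate (mixture of diastereomers) | CCCCCC(OS(C)(=O)=O)C(Oc1cc(OCc2ccccc2)cc(C)c1C(=O)OC)C(=O)OC
F7 | step 7 | tert-butyl 3-[5-(benzyloxy)-2-(methoxycarbonyl)-3-methylphenoxy]-4,6-dihydroxy-2-pentylbenzoate | CCCCCc1c(C(=O)OC(C)(C)C)c(O)cc(O)c1Oc1cc(OCc2ccccc2)cc(C)c1C(=O)OC
F8 | step 7 | tert-butyl 4-(benzyloxy)-3-[5-(benzyloxy)-2-(methoxycarbonyl)-3-methylphenoxy]-6-hydroxy-2-pentylbenzoate | CCCCCc1c(C(=O)OC(C)(C)C)c(O)cc(OCc2ccccc2)c1Oc1cc(OCc2ccccc2)cc(C)c1C(=O)OC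
F9 | step 7 | tert-butyl 4-(benzyloxy)-3-[5-(benzyloxy)-2-(methoxycarbonyl)-3-methylphenoxy]-6-methoxy-2-pentylbenzoate | CCCCCc1c(C(=O)OC(C)(C)C)c(OC)cc(OCc2ccccc2)c1Oc1cc(OCc2ccccc2)cc(C)c1C(=O)OC
F10 | step 7 | 4-(benzyloxy)-3-[5-(benzyloxy)-2-(methoxycarbonyl)-3-methylphenoxy]-6-methoxy-2-pentylbenzoic acid | CCCCCc1c(C(=O)O)c(OC)cc(OCc2ccccc2)c1Oc1cc(OCc2ccccc2)cc(C)c1C(=O)OC
F11 | step 8 | methyl 4-(benzyloxy)-2-({4-methoxy-6-pentyl-2-[(trimethylsilyl)oxy]cyclohexa-1,3-dien-1-yl}oxy)-6-methylbenzoate (racemic) | CCCCCC1CC(OC)=CC(O[Si](C)(C)C)=C1Oc1cc(OCc2ccccc2)cc(C)c1C(=O)OC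
F12 | step 12 | 4-(benzyloxy)-2-[2-(benzyloxy)-4-methoxy-6-pentylphenoxy]-6-methylbenzoic acid | CCCCCc1cc(OC)cc(OCc2ccccc2)c1Oc1cc(OCc2ccccc2)cc(C)c1C(=O)O
F13 | step 12 | 4-(benzyloxy)-2-[2-(benzyloxy)-4-methoxy-6-pentylphenoxy]-6-(2-oxoheptyl)benzoic acid | CCCCCC(=O)Cc1cc(OCc2ccccc2)cc(Oc2c(CCCCC)cc(OC)cc2OCc2ccccc2)c1C(=O)O
A1 | alternative 1 | 8-[2-(benzyloxy)-4-methoxy-6-pentylphenoxy]-1-oxo-3-pentyl-3,4-dihydro-1H-isochromen-6-yl acetate (racemic) | CCCCCC1Cc2cc(OC(C)=O)cc(Oc3c(CCCCC)cc(OC)cc3OCc3ccccc3)c2C(=O)O1
A2 | alternative 1 | undeca-1,3-diyn-6-yl 3-[2-(benzyloxy)-4-methoxy-6-pentylphenoxy]prop-2-ynoate (racemic) | C#CC#CCC(CCCCC)OC(=O)C#COc1c(CCCCC)cc(OC)cc1OCc1ccccc1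
A3 | alternative 1 | 2-(benzyloxy)-4-methoxy-6-pentylphenol | CCCCCc1cc(OC)cc(OCc2ccccc2)c1O
A4 | alternative 2 | 2,4-bis(benzyloxy)-6-[2-(benzyloxy)-4-methoxy-6-pentylphenoxy]benzoic acid | OC(=O)c1c(OCc2ccccc2)cc(OCc2ccccc2)cc1Oc1c(CCCCC)cc(OC)cc1OCc1ccccc1
A5 | alternative 2 | 3,5-bis(benzyloxy)-2-(trimethylsilyl)phenyl trifluoromethanesulfonate | C[Si](C)(C)c1c(OCc2ccccc2)cc(OCc2ccccc2)cc1OS(=O)(=O)C(F)(F)F
A6 | alternative 3 | 6-(benzyloxy)-8-[2-(benzyloxy)-4-methoxy-6-pentylphenoxy]-3-pentyl-1H-isochromen-1-one | CCCCCc1cc2cc(OCc3ccccc3)cc(Oc3c(CCCCC)cc(OC)cc3OCc3ccccc3)c2c(=O)o1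
A7 | alternative 3 | 4-(benzyloxy)-2-[2-(benzyloxy)-4-methoxy-6-pentylphenoxy]benzoic acid | OC(=O)c1ccc(OCc2ccccc2)cc1Oc1c(CCCCC)cc(OC)cc1OCc1ccccc1
A8 | alternative 3 | 1-[dimethyl(oxo)-λ6-sulfanylidene]heptan-2-one | CCCCCC(=O)C=S(C)(C)=O
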